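**Retrosynthetic overview**

- The target is a 6-oxabicyclo[3.2.2]non-3-ene-2,7-dione: a seven-membered carbocycle, C(=O)–C(allyl)=CH–C(OMe)(O)–CH(Me)–CH(Ar)–CH, whose ketal carbon and α-keto CH are spanned by an O–C(=O) lactone bridge.
- Feature used: in this carbocycle the ring ketone carbon and the methoxy ketal carbon stand 1,4 to each other across the cis C=C that carries the allyl group, a dissonant 2-ene-1,4-dione in masked form.
- Opening the pseudo-ester (ketal C–O) and removing the carboxyl carbon α to the ring ketone leads back to 2-allyl-5-methyl-6-aryl-cyclohept-2-ene-1,4-dione. Its C(=O)–C(allyl) bond is cut as acyl anion plus ynone β-carbon, which gives an open-chain ynone aldehyde.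
- The ynone aldehyde comes from a 1,5-diol, built from the organocatalytic Michael adduct of propanal and the arylidene malonate (C–Me and C–Ar centres) and the acetylide of pent-1-en-4-yne.
- Ring order: carbocycle first (carbene-catalysed 7-endo-dig acyl-anion closure), lactone bridge last (carboxylation, then transannular pseudo-ester closure that sets both bridgehead centres).

Key step: step 8

Assumption: the (S)-diarylprolinol silyl ether is taken to give the syn Michael adduct with the facial sense it shows towards nitroalkenes; the carbinol centre made in step 3 is carried as a mixture because step 6 oxidises it; atom labels C1–C7 in steps 8–10 follow the ring numbering of 13.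

**Route**

Step 1
Reactants: 1 3,4,5-trimethoxybenzaldehyde; 2 dimethyl malonate
Product: 3 dimethyl 2-(3,4,5-trimethoxybenzylidene)propanedioate
Conditions: piperidine (10 mol %), AcOH (10 mol %), toluene, reflux, Dean–Stark
Reagents that add atoms: none
Why: Knoevenagel condensation driven by azeotropic removal of water; the symmetrical malonate leaves no alkene geometry to control.

Step 2
Reactants: 3 dimethyl 2-(3,4,5-trimethoxybenzylidene)propanedioate; 4 propanal
Product: 5 dimethyl 2-[(1R,2R)-2-methyl-3-oxo-1-(3,4,5-trimethoxyphenyl)propyl]propanedioate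
Conditions: (S)-α,α-diphenylprolinol trimethylsilyl ether (20 mol %), 4 (5 equiv), CHCl3, 4 °C
Reagents that add atoms: none
Why: Enamine-catalysed Michael addition in which the E-enamine of propanal should attack the arylidene malonate through an acyclic synclinal transition state from the face not shielded by the diphenyl(silyloxy)methyl group, setting the C–Me and C–Ar centres together as the syn (R,R) pair.

Step 3
Reactants: 5 dimethyl 2-[(1R,2R)-2-methyl-3-oxo-1-(3,4,5-trimethoxyphenyl)propyl]propanedioate; 6 pent-1-en-4-yne
Product: 7 dimethyl 2-[(1R,2R)-3-hydroxy-2-methyl-1-(3,4,5-trimethoxyphenyl)oct-7-en-4-yn-1-yl]propanedioate (C3 epimers)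
Conditions: 6 (2.5 equiv), n-BuLi (2.3 equiv), THF, −78 °C; then 5, −78 °C; AcOH quench at −78 °C
Reagents that add atoms: none
Why: 1,2-Addition of a lithium acetylide to the aldehyde, with the first equivalent of acetylide spent on the malonate C–H, whose enolate then protects the esters; the new carbinol centre is uncontrolled and is removed by oxidation in step 6.

Step 4
Reactants: 7 dimethyl 2-[(1R,2R)-3-hydroxy-2-methyl-1-(3,4,5-trimethoxyphenyl)oct-7-en-4-yn-1-yl]propanedioate
Product: 9 (4S,5R)-5-methyl-6-(pent-4-en-1-yn-1-yl)-4-(3,4,5-trimethoxyphenyl)oxan-2-one (C6 epimers), via carbomethoxy lactone 8 (not isolated)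
Conditions: LiCl (3 equiv), H2O (2 equiv), DMSO, 140 °C
Reagents that add atoms: none
Why: Krapcho dealkoxycarbonylation, in which the δ-hydroxy diester lactonises on heating, chloride demethylates the remaining ester and the carboxylate loses CO2; the near-neutral medium should leave the skipped enyne and the two non-acidic stereocentres untouched.

Step 5
Reactants: 9 (4S,5R)-5-methyl-6-(pent-4-en-1-yn-1-yl)-4-(3,4,5-trimethoxyphenyl)oxan-2-one
Product: 10 (3S,4R)-4-methyl-3-(3,4,5-trimethoxyphenyl)dec-9-en-6-yne-1,5-diol (C5 epimers)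
Conditions: LiBH4 (2 equiv), THF, 0 °C → rt; aqueous work-up
Reagents that add atoms: none
Why: Borohydride reduction of a lactone to the diol; LiBH4 is chosen because it does not hydrometalate the alkyne of a propargylic alcohol, and any uncyclised hydroxy ester from step 4 converges on the same diol.

Step 6
Reactants: 10 (3S,4R)-4-methyl-3-(3,4,5-trimethoxyphenyl)dec-9-en-6-yne-1,5-diol
Product: 11 (3S,4R)-1-hydroxy-4-methyl-3-(3,4,5-trimethoxyphenyl)dec-9-en-6-yn-5-one
Conditions: activated MnO2 (15 equiv), CH2Cl2, rt
Reagents that add atoms: none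
Why: MnO2 oxidises the propargylic alcohol chemoselectively and leaves the saturated primary alcohol, which avoids the lactol and lactone that would form if the primary alcohol of the 1,5-diol were oxidised first; no base is present.

Step 7
Reactants: 11 (3S,4R)-1-hydroxy-4-methyl-3-(3,4,5-trimethoxyphenyl)dec-9-en-6-yn-5-one
Product: 12 (3S,4R)-4-methyl-5-oxo-3-(3,4,5-trimethoxyphenyl)dec-9-en-6-ynal
Conditions: Dess–Martin periodinane (1.3 equiv), CH2Cl2, 0 °C → rt
Reagents that add atoms: none
Why: Dess–Martin oxidation of the primary alcohol in a base-free, mildly acidic medium, so the CH2 between alkyne and vinyl group should not isomerise and the centre α to the ynone should not epimerise.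

Step 8
Reactants: 12 (3S,4R)-4-methyl-5-oxo-3-(3,4,5-trimethoxyphenyl)dec-9-en-6-ynal
Product: 13 (5R,6S)-5-methyl-2-(prop-2-en-1-yl)-6-(3,4,5-trimethoxyphenyl)cyclohept-2-ene-1,4-dione
Conditions: 2-(pentafluorophenyl)-6,7-dihydro-5H-pyrrolo[2,1-c][1,2,4]triazol-2-ium tetrafluoroborate (20 mol %), NaOAc (20 mol %), toluene (0.01 M), 40 °C
Reagents that add atoms: none
Why: Proposed new method: the triazolylidene released by acetate adds to the aldehyde and, after proton transfer, the enaminol (acyl-anion equivalent) attacks the ynone β-carbon, the alkyne carbon that carries the CH2CH=CH2 group; protonation of the resulting α-keto vinyl anion (a bent, ring-held allenolate) by AcOH and loss of the carbene give the 2-ene-1,4-dione. The closest known reactions are the carbene-catalysed intramolecular Stetter reaction onto enones and enoates and the carbene-catalysed hydroacylation of activated alkynes; a ynone acceptor closing a seven-membered ring has not been shown. The carbocycle closes in the 7-endo-dig mode, the only Michael-type mode, since 6-exo attack would fall on the α-carbon of the ynone. No stereocentre is formed: the ring alkene can only be cis, and chain centres C3 and C4 become C6 and C5 of 13 unchanged, C5 already lying in the trans arrangement to the aryl group that should be the more stable one. The step needs carbene addition to the aldehyde to win over attack on the ynone and over isomerisation of the skipped enyne CH2; the weak acetate base, the low carbene concentration from an electron-poor N-C6F5 triazolium salt and high dilution (which also suppresses benzoin coupling) are meant to secure this.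

Step 9
Reactants: 13 (5R,6S)-5-methyl-2-(prop-2-en-1-yl)-6-(3,4,5-trimethoxyphenyl)cyclohept-2-ene-1,4-dione
Product: 14 (6R,7R)-6-methyl-2,5-dioxo-3-(prop-2-en-1-yl)-7-(3,4,5-trimethoxyphenyl)cyclohept-3-ene-1-carboxylic acid (C1 epimers and enol, used crude at 0 °C)
Conditions: LiN(SiMe3)2 (1.1 equiv), THF, −78 °C; cannulate into CO2-saturated THF, −78 °C; cold 1 M HCl
Reagents that add atoms: carbon dioxide O=C=O
Why: Kinetic enolate formation at the less hindered α′-CH2 (C7 of 13, next to the C1 carbonyl that directs the lithium amide) followed by carboxylation of the lithium enolate with CO2; the new centre lies between ketone and acid, is epimerisable and is left undefined until step 10.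

Step 10
Reactants: 14 (6R,7R)-6-methyl-2,5-dioxo-3-(prop-2-en-1-yl)-7-(3,4,5-trimethoxyphenyl)cyclohept-3-ene-1-carboxylic acid
Product: 16 (1R,5S,8R,9R)-5-methoxy-9-methyl-3-(prop-2-en-1-yl)-8-(3,4,5-trimethoxyphenyl)-6-oxabicyclo[3.2.2]non-3-ene-2,7-dione (target), via dimethyl ketal acid 15 (not isolated)
Conditions: HC(OMe)3 (2 equiv), pyridinium p-toluenesulfonate (10 mol %), CH2Cl2, 0 °C → rt
Reagents that add atoms: trimethyl orthoformate COC(OC)OC
Why: Acid-catalysed pseudo-ester formation, in which the orthoformate ketalises the C4 carbonyl (the one not tied up in the enolised β-keto acid) and the methoxy oxocarbenium ion of that ketal is captured across the ring by the C7 carboxyl to close the six-membered lactone bridge; because ketal exchange is reversible and C7 epimerises through the enol, both bridge centres are set together under equilibrating conditions, closure anti to the adjacent C5 methyl (carboxyl cis to the C6 aryl group) giving the (1R,5S) bridge of the target.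

**Compound list**

1 | 3,4,5-trimethoxybenzaldehyde | COc1cc(C=O)cc(OC)c1OC | starting material
2 | dimethyl malonate | COC(=O)CC(=O)OC | starting material
3 | dimethyl 2-(3,4,5-trimethoxybenzylidene)propanedioate | COC(=O)C(=Cc1cc(OC)c(OC)c(OC)c1)C(=O)OC | intermediate
4 | propanal | CCC=O | starting material
5 | dimethyl 2-[(1R,2R)-2-methyl-3-oxo-1-(3,4,5-trimethoxyphenyl)propyl]propanedioate | COC(=O)C(C(=O)OC)[C@H](c1cc(OC)c(OC)c(OC)c1)[C@@H](C)C=O | intermediate
6 | pent-1-en-4-yne | C#CCC=C | starting material
7 | dimethyl 2-[(1R,2R)-3-hydroxy-2-methyl-1-(3,4,5-trimethoxyphenyl)oct-7-en-4-yn-1-yl]propanedioate (C3 epimers) | COC(=O)C(C(=O)OC)[C@H](c1cc(OC)c(OC)c(OC)c1)[C@@H](C)C(O)C#CCC=C | intermediate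
8 | methyl (4R,5R)-5-methyl-2-oxo-6-(pent-4-en-1-yn-1-yl)-4-(3,4,5-trimethoxyphenyl)oxane-3-carboxylate (C3 and C6 epimers, not isolated) | COC(=O)C1C(=O)OC(C#CCC=C)[C@H](C)[C@H]1c1cc(OC)c(OC)c(OC)c1 | intermediate
9 | (4S,5R)-5-methyl-6-(pent-4-en-1-yn-1-yl)-4-(3,4,5-trimethoxyphenyl)oxan-2-one (C6 epimers) | O=C1C[C@H](c2cc(OC)c(OC)c(OC)c2)[C@@H](C)C(C#CCC=C)O1 | intermediate
10 | (3S,4R)-4-methyl-3-(3,4,5-trimethoxyphenyl)dec-9-en-6-yne-1,5-diol (C5 epimers) | OCC[C@H](c1cc(OC)c(OC)c(OC)c1)[C@@H](C)C(O)C#CCC=C | intermediate
11 | (3S,4R)-1-hydroxy-4-methyl-3-(3,4,5-trimethoxyphenyl)dec-9-en-6-yn-5-one | OCC[C@H](c1cc(OC)c(OC)c(OC)c1)[C@@H](C)C(=O)C#CCC=C | intermediate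
12 | (3S,4R)-4-methyl-5-oxo-3-(3,4,5-trimethoxyphenyl)dec-9-en-6-ynal | O=CC[C@H](c1cc(OC)c(OC)c(OC)c1)[C@@H](C)C(=O)C#CCC=C | intermediate
13 | (5R,6S)-5-methyl-2-(prop-2-en-1-yl)-6-(3,4,5-trimethoxyphenyl)cyclohept-2-ene-1,4-dione | C=CCC1=CC(=O)[C@H](C)[C@@H](c2cc(OC)c(OC)c(OC)c2)CC1=O | intermediate
14 | (6R,7R)-6-methyl-2,5-dioxo-3-(prop-2-en-1-yl)-7-(3,4,5-trimethoxyphenyl)cyclohept-3-ene-1-carboxylic acid (C1 epimers) | C=CCC1=CC(=O)[C@H](C)[C@@H](c2cc(OC)c(OC)c(OC)c2)C(C(=O)O)C1=O | intermediate
15 | (6R,7R)-5,5-dimethoxy-6-methyl-2-oxo-3-(prop-2-en-1-yl)-7-(3,4,5-trimethoxyphenyl)cyclohept-3-ene-1-carboxylic acid (C1 epimers, not isolated) | C=CCC1=CC(OC)(OC)[C@H](C)[C@@H](c2cc(OC)c(OC)c(OC)c2)C(C(=O)O)C1=O | intermediate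
16 | (1R,5S,8R,9R)-5-methoxy-9-methyl-3-(prop-2-en-1-yl)-8-(3,4,5-trimethoxyphenyl)-6-oxabicyclo[3.2.2]non-3-ene-2,7-dione | C=CCC1=C[C@@]2(OC)OC(=O)[C@@H](C1=O)[C@H](c1cc(OC)c(OC)c(OC)c1)[C@H]2C | target

**Step count and risks**

Total step count: 10. Longest linear sequence: 10 steps (fully linear from 1).

Steps most likely to fail:

1. Step 8 (new method). The carbene may add to the ynone instead of the aldehyde, the base may isomerise the skipped enyne CH2 to an allenyl or dienyl ketone, closure may go 6-exo at the α-carbon, or the seven-membered closure may lose to benzoin-type oligomerisation. Fallback with known chemistry, setting out from 12 and returning at 13: anti addition of HI across the ynone (NaI, AcOH, rt) should give (3S,4R,6Z)-7-iodo-4-methyl-5-oxo-3-(3,4,5-trimethoxyphenyl)deca-6,9-dienal F1. An intramolecular Nozaki–Hiyama–Kishi coupling (CrCl2, catalytic NiCl2, DMF, high dilution, rt) then joins the iodine-bearing carbon to the aldehyde and gives (6S,7R)-4-hydroxy-7-methyl-3-(prop-2-en-1-yl)-6-(3,4,5-trimethoxyphenyl)cyclohept-2-en-1-one F2 as a carbinol mixture. Dess–Martin oxidation of this allylic alcohol gives 13.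

2. Step 10. The lactone bridge may close on the face that carries the C5 methyl group, or the acid may be diverted to the open methyl ester or ketal, or lose CO2 before closure. Fallback by kinetic acyl activation instead of equilibrating ketal exchange, setting out from 14 and ending at 16: (COCl)2 with catalytic DMF in CH2Cl2 at −20 °C should give the ring-closed pseudo-acid chloride (1R,5R,8S,9R)-5-chloro-9-methyl-3-(prop-2-en-1-yl)-8-(3,4,5-trimethoxyphenyl)-6-oxabicyclo[3.2.2]non-3-ene-2,7-dione F3. Silver-assisted methanolysis (Ag2CO3, MeOH, CH2Cl2, −20 °C) then replaces chloride by methoxide at the bridgehead to give 16.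

3. Step 9. Deprotonation may occur at C5–H or at the allyl CH2 (γ to the C4 carbonyl) instead of C7, or the β-keto acid may lose CO2 on work-up. Fallback by thermodynamic, chelation-controlled carboxylation, setting out from 13 and returning at 14: CO2 (1 atm), MgCl2 and Et3N in MeCN at rt should give the magnesium chelate of the enolised β-keto carboxylate F4, which can form only at the α-CH2 position; cold dilute HCl releases 14.

**Further compounds**

F1 | step 8 | (3S,4R,6Z)-7-iodo-4-methyl-5-oxo-3-(3,4,5-trimethoxyphenyl)deca-6,9-dienal | O=CC[C@H](c1cc(OC)c(OC)c(OC)c1)[C@@H](C)C(=O)/C=C(\I)CC=C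
F2 | step 8 | (6S,7R)-4-hydroxy-7-methyl-3-(prop-2-en-1-yl)-6-(3,4,5-trimethoxyphenyl)cyclohept-2-en-1-one (C4 epimers) | C=CCC1=CC(=O)[C@H](C)[C@@H](c2cc(OC)c(OC)c(OC)c2)CC1O
F3 | step 10 | (1R,5R,8S,9R)-5-chloro-9-methyl-3-(prop-2-en-1-yl)-8-(3,4,5-trimethoxyphenyl)-6-oxabicyclo[3.2.2]non-3-ene-2,7-dione | C=CCC1=C[C@@]2(Cl)OC(=O)[C@@H](C1=O)[C@H](c1cc(OC)c(OC)c(OC)c1)[C@H]2C
F4 | step 9 | magnesium chelate of the enolate carboxylate dianion of 14 (stereocentres as in 13) | [Mg+2].[O-]C(=O)C1=C([O-])C(CC=C)=CC(=O)[C@H](C)[C@H]1c2cc(OC)c(OC)c(OC)c2
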